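**Plan**

1. Chain numbering: C1≡C2–C3=C4–C5–C6(O)–C7(Cl)–C8–C9(Cl)–C10(OAc)–C11–C12(O)–C13(Br)–C14–C15; the oxocane is O/C6–C12. Retrosynthesis removes the acetate, cuts C3=C4 (enyne cross-metathesis) and C5–C6 (allylation of a C6 lactol acetate), leaving an oxocan-2-one with C6 as lactone carbonyl.
2. Key cut: C7–C8 together with C9–Cl. The C7(Cl)–C8H2–C9(Cl) 1,3-dichloride next to the oxygen-bearing ring carbon C6 is the adduct of a dichloroacetate α-radical and a vinyl group, so the lactone opens to the dichloroacetate of a pent-4-enyl alcohol (ester on O–C12, alkene C8=C9).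
3. That alcohol is cut at C12–O and C13–Br (bromocarbonate cyclisation of (S,E)-octa-1,5-dien-3-ol), and the dienol at C9–C10 (vinyl addition to (E)-hex-3-enal).
4. Forward: chain C8–C15, then the acyclic C10/C12/C13 triad, then the eight-membered lactone by 8-endo chlorine-atom-transfer radical cyclisation (the only ring-forming step of the skeleton), then the C6 side chain, the enyne and the acetate.
5. Stereochemistry: C10 from a Sharpless kinetic resolution; C12 and C13 from C10 by 1,3-induction and anti addition; C9 (anti to C10–O) and C7 (exo-face chlorine return) in the radical cyclisation; C6 by exo-face attack on the oxocarbenium ion; the Z-alkene from enyne cross-metathesis.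

Key step: step 9

Remark: the secondary C13 bromide made in step 5 is carried to the end, on the assumption that an unactivated, β-oxygenated secondary bromide is inert to the later reagents (hydride at −78 °C, monovalent copper with an amine ligand, silyl triflate, ruthenium alkylidene, buffered fluoride).

**Route**

Step 1
Reactants: 1 (E)-hex-3-en-1-ol
Product: 2 (E)-hex-3-enal
Conditions: Dess–Martin periodinane, CH2Cl2, 0 °C to rt; used crude
Reagents that add atoms: none
Why: Dess–Martin oxidation stops at the aldehyde under near-neutral conditions that should not move the β,γ-alkene into conjugation; no stereocentre is formed.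

Step 2
Reactants: 2 (E)-hex-3-enal
Product: 3 racemic (E)-octa-1,5-dien-3-ol
Conditions: vinylmagnesium bromide, THF, −78 °C; then H2O work-up
Reagents that add atoms: vinylmagnesium bromide, C=C[Mg]Br
Why: Grignard 1,2-addition at low temperature should outrun enolisation of the β,γ-unsaturated aldehyde and gives the vinyl carbinol (C10) as the racemate.

Step 3
Reactants: 3 racemic (E)-octa-1,5-dien-3-ol
Product: 4 (3S,5E)-octa-1,5-dien-3-ol
Conditions: Ti(OiPr)4 (0.1 equiv), D-(−)-diisopropyl tartrate (0.15 equiv), t-BuOOH (0.6 equiv), 4 Å molecular sieves, CH2Cl2, −20 °C; run to a little over half conversion, chromatography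
Reagents that add atoms: none
Why: Sharpless kinetic resolution: with the D-(−)-tartrate the R enantiomer of a 1-alken-3-ol is epoxidised much faster, so the S alcohol (future C10) should be recovered in high enantiomeric purity, and the homoallylic E-alkene is not a substrate for the titanium tartrate system.

Step 4
Reactants: 4 (3S,5E)-octa-1,5-dien-3-ol
Product: 5 tert-butyl (3S,5E)-octa-1,5-dien-3-yl carbonate
Conditions: Boc2O, DMAP (0.1 equiv), CH3CN, rt
Reagents that add atoms: di-tert-butyl dicarbonate, CC(C)(C)OC(=O)OC(=O)OC(C)(C)C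
Why: DMAP-catalysed O-acylation installs the internal carbonate nucleophile for the next step without touching C10.

Step 5
Reactants: 5 tert-butyl (3S,5E)-octa-1,5-dien-3-yl carbonate
Product: 6 (4S,6R)-6-[(1S)-1-bromopropyl]-4-ethenyl-1,3-dioxan-2-one
Conditions: N-bromosuccinimide (1.2 equiv), CH3CN, −20 to 0 °C, dark
Reagents that add atoms: N-bromosuccinimide, O=C1CCC(=O)N1Br
Why: Bromocarbonate cyclisation (electrophilic halocyclisation of a homoallylic tert-butyl carbonate): the more electron-rich E-disubstituted alkene takes up the bromonium ion, the carbonyl oxygen closes 6-exo at C12 through a chair with the vinyl group equatorial (4,6-cis, so C10/C12 syn), and anti addition across the E-alkene puts bromine on C13 (12R,13S) with loss of 2-methylpropene.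

Step 6
Reactants: 6 (4S,6R)-6-[(1S)-1-bromopropyl]-4-ethenyl-1,3-dioxan-2-one
Product: 7 (3S,5R,6S)-6-bromooct-1-ene-3,5-diol
Conditions: i-Bu2AlH (4 equiv), CH2Cl2, −78 to −40 °C; aq. potassium sodium tartrate
Reagents that add atoms: none
Why: Hydride reduction of the cyclic carbonate releases the diol at low temperature through aluminium alkoxides that are too weakly nucleophilic to close the C12–C13 epoxide, which a basic methanolysis would give.

Step 7
Reactants: 7 (3S,5R,6S)-6-bromooct-1-ene-3,5-diol
Product: 8 (3S,4R,6S)-3-bromo-6-[(tert-butyldimethylsilyl)oxy]oct-7-en-4-ol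
Conditions: TBSCl (1.05 equiv), imidazole, DMF, −20 to 0 °C
Reagents that add atoms: tert-butyldimethylsilyl chloride, CC(C)(C)[Si](C)(C)Cl
Why: Silyl ether formation should occur at the allylic C10 hydroxyl, which is less hindered and more nucleophilic than the C12 hydroxyl flanked by the branched, inductively deactivating CHBr carbon.

Step 8
Reactants: 8 (3S,4R,6S)-3-bromo-6-[(tert-butyldimethylsilyl)oxy]oct-7-en-4-ol
Product: 9 (3S,4R,6S)-3-bromo-6-[(tert-butyldimethylsilyl)oxy]oct-7-en-4-yl dichloroacetate
Conditions: Cl2CHCOCl (1.5 equiv), pyridine, DMAP (cat.), CH2Cl2, −20 to 0 °C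
Reagents that add atoms: dichloroacetyl chloride, O=C(Cl)C(Cl)Cl
Why: Acylation with the acid chloride under weakly basic conditions gives the pent-4-enyl dichloroacetate (C6 and C7 with both chlorines) without epoxide formation from the bromohydrin or change at any stereocentre.

Step 9
Reactants: 9 (3S,4R,6S)-3-bromo-6-[(tert-butyldimethylsilyl)oxy]oct-7-en-4-yl dichloroacetate
Product: 10 (3S,5S,6S,8R)-8-[(1S)-1-bromopropyl]-6-[(tert-butyldimethylsilyl)oxy]-3,5-dichlorooxocan-2-one
Conditions: CuCl (0.3 equiv), tris(2-pyridylmethyl)amine (0.3 equiv), degassed 1,2-dichloroethane (0.01 M), 80 °C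
Reagents that add atoms: none
Why: Monovalent copper abstracts one chlorine of the dichloroacetate to give the α-chloro ester radical at C7, which adds to the terminal alkene carbon C8, and the resulting secondary C9 radical takes chlorine back from the divalent copper chloride complex, so the C7–C8 bond, the oxocanone ring and both C–Cl bonds arise in one redox-neutral isomerisation (an intramolecular Kharasch addition; closest known type: copper-catalysed chlorine-atom-transfer cyclisation of pent-4-enyl di- and trichloroacetates to eight-membered lactones). The ring closes in the 8-endo-trig mode, which is compatible with the preferred Z conformation of the ester, whereas 7-exo closure would require attack at the substituted alkene carbon next to the C10 silyloxy group. C9 is set by 1,2-induction, chlorine being delivered to the ring radical anti to the adjacent OTBS group (C9–Cl trans to C10–O). C7 is set by chlorine return to the exo face of the lactone α-radical in the conformer that keeps the C12 side chain pseudo-equatorial, giving the pseudo-axial chloride trans to that side chain; because this α-chloro lactone C–Cl bond stays reversibly activated by the catalyst, the centre should converge on that isomer, which is also the one favoured by the α-halo carbonyl dipole effect. The step needs activation of the dichloroester in preference to the unactivated C13–Br bond, secured by the large difference in reducibility and by the amine ligand, and cyclisation in preference to oligomerisation, secured by high dilution.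

Step 10
Reactants: 10 (3S,5S,6S,8R)-8-[(1S)-1-bromopropyl]-6-[(tert-butyldimethylsilyl)oxy]-3,5-dichlorooxocan-2-one
Product: 12 (3S,5S,6S,8R)-8-[(1S)-1-bromopropyl]-6-[(tert-butyldimethylsilyl)oxy]-3,5-dichlorooxocan-2-yl acetate (both C2 anomers), via diisobutylaluminium hemiacetal 11 (not isolated)
Conditions: i-Bu2AlH (1.2 equiv), CH2Cl2, −78 °C; then pyridine, DMAP, Ac2O, −78 to −20 °C
Reagents that add atoms: acetic anhydride, CC(=O)OC(C)=O
Why: Reductive acetylation: hydride reduction at −78 °C stops at the tetrahedral aluminium hemiacetal (stabilised by the α-chlorine), which is acetylated in situ before it can open to the hydroxy aldehyde, and the anomeric mixture is of no consequence.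

Step 11
Reactants: 12 (3S,5S,6S,8R)-8-[(1S)-1-bromopropyl]-6-[(tert-butyldimethylsilyl)oxy]-3,5-dichlorooxocan-2-yl acetate
Product: 13 (2S,3S,5S,6S,8R)-8-[(1S)-1-bromopropyl]-6-[(tert-butyldimethylsilyl)oxy]-3,5-dichloro-2-(prop-2-en-1-yl)oxocane
Conditions: allyltrimethylsilane (5 equiv), Me3SiOTf (0.3 equiv), CH2Cl2, −78 to −30 °C
Reagents that add atoms: allyltrimethylsilane, C=CC[Si](C)(C)C
Why: Hosomi–Sakurai C-allylation through the eight-membered oxocarbenium ion: the allylsilane should attack the exo face of the conformer with the C12 side chain pseudo-equatorial and the C7 chlorine pseudo-axial (the endo face being screened by the transannular C9/C10 substituents), which sets C6 trans to the C12 side chain and cis to the C7 chlorine.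

Step 12
Reactants: 14 ethynyltriisopropylsilane; 15 vinyl bromide
Product: 16 (but-3-en-1-yn-1-yl)triisopropylsilane
Conditions: PdCl2(PPh3)2 (2 mol %), CuI (4 mol %), i-Pr2NH, THF, 0 °C to rt
Reagents that add atoms: none
Why: Sonogashira coupling of a terminal alkyne with a vinyl halide gives the silyl-protected conjugated enyne used as the metathesis partner.

Step 13
Reactants: 13 (2S,3S,5S,6S,8R)-8-[(1S)-1-bromopropyl]-6-[(tert-butyldimethylsilyl)oxy]-3,5-dichloro-2-(prop-2-en-1-yl)oxocane; 16 (but-3-en-1-yn-1-yl)triisopropylsilane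
Product: 17 (2S,3S,5S,6S,8R)-8-[(1S)-1-bromopropyl]-6-[(tert-butyldimethylsilyl)oxy]-3,5-dichloro-2-[(2Z)-5-(triisopropylsilyl)pent-2-en-4-yn-1-yl]oxocane
Conditions: second-generation Grubbs catalyst (10 mol %), 16 (3 equiv), benzene, 60 °C
Reagents that add atoms: none
Why: Olefin cross-metathesis of a terminal alkene with a silyl-capped conjugated enyne, a pairing known to favour the Z-enyne (the slim alkynyl group tolerates the cis-substituted ruthenacyclobutane and the product resists secondary metathesis); 13 carries no other alkene, and the halides and silyl ether are inert.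

Step 14
Reactants: 17 (2S,3S,5S,6S,8R)-8-[(1S)-1-bromopropyl]-6-[(tert-butyldimethylsilyl)oxy]-3,5-dichloro-2-[(2Z)-5-(triisopropylsilyl)pent-2-en-4-yn-1-yl]oxocane
Product: 18 (2R,4S,5S,7S,8S)-2-[(1S)-1-bromopropyl]-5,7-dichloro-8-[(2Z)-pent-2-en-4-yn-1-yl]oxocan-4-ol
Conditions: Bu4NF/AcOH (1:1, 4 equiv), THF, 0 °C to rt
Reagents that add atoms: none
Why: Fluoride-mediated desilylation removes the alkynyl silyl group and the silyl ether together, and the acetic acid buffer keeps the C10 oxygen protonated so that it cannot displace the trans C9 chloride (epoxide) and tempers elimination at the C13 bromide.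

Step 15
Reactants: 18 (2R,4S,5S,7S,8S)-2-[(1S)-1-bromopropyl]-5,7-dichloro-8-[(2Z)-pent-2-en-4-yn-1-yl]oxocan-4-ol
Product: 19 (2R,4S,5S,7S,8S)-2-[(1S)-1-bromopropyl]-5,7-dichloro-8-[(2Z)-pent-2-en-4-yn-1-yl]oxocan-4-yl acetate
Conditions: Ac2O, pyridine, DMAP (cat.), CH2Cl2, 0 °C to rt
Reagents that add atoms: acetic anhydride, CC(=O)OC(C)=O
Why: DMAP-catalysed acetylation of the secondary alcohol gives the target without affecting any stereocentre.

**Compound list**

1 | (E)-hex-3-en-1-ol | CC/C=C/CCO | starting material
2 | (E)-hex-3-enal | CC/C=C/CC=O | intermediate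
3 | racemic (E)-octa-1,5-dien-3-ol | C=CC(O)C/C=C/CC | intermediate
4 | (3S,5E)-octa-1,5-dien-3-ol | C=C[C@@H](O)C/C=C/CC | intermediate
5 | tert-butyl (3S,5E)-octa-1,5-dien-3-yl carbonate | C=C[C@@H](OC(=O)OC(C)(C)C)C/C=C/CC | intermediate
6 | (4S,6R)-6-[(1S)-1-bromopropyl]-4-ethenyl-1,3-dioxan-2-one | C=C[C@@H]1C[C@H]([C@@H](Br)CC)OC(=O)O1 | intermediate
7 | (3S,5R,6S)-6-bromooct-1-ene-3,5-diol | C=C[C@@H](O)C[C@@H](O)[C@@H](Br)CC | intermediate
8 | (3S,4R,6S)-3-bromo-6-[(tert-butyldimethylsilyl)oxy]oct-7-en-4-ol | C=C[C@@H](O[Si](C)(C)C(C)(C)C)C[C@@H](O)[C@@H](Br)CC | intermediate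
9 | (3S,4R,6S)-3-bromo-6-[(tert-butyldimethylsilyl)oxy]oct-7-en-4-yl dichloroacetate | C=C[C@@H](O[Si](C)(C)C(C)(C)C)C[C@@H](OC(=O)C(Cl)Cl)[C@@H](Br)CC | intermediate
10 | (3S,5S,6S,8R)-8-[(1S)-1-bromopropyl]-6-[(tert-butyldimethylsilyl)oxy]-3,5-dichlorooxocan-2-one | O=C1O[C@@H]([C@@H](Br)CC)C[C@H](O[Si](C)(C)C(C)(C)C)[C@@H](Cl)C[C@@H]1Cl | intermediate
11 | diisobutylaluminium hemiacetal of 10 (O-aluminated lactol, C2 epimers) | CC(C)C[Al](CC(C)C)OC1O[C@@H]([C@@H](Br)CC)C[C@H](O[Si](C)(C)C(C)(C)C)[C@@H](Cl)C[C@@H]1Cl | intermediate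
12 | (3S,5S,6S,8R)-8-[(1S)-1-bromopropyl]-6-[(tert-butyldimethylsilyl)oxy]-3,5-dichlorooxocan-2-yl acetate (C2 anomers) | CC(=O)OC1O[C@@H]([C@@H](Br)CC)C[C@H](O[Si](C)(C)C(C)(C)C)[C@@H](Cl)C[C@@H]1Cl | intermediate
13 | (2S,3S,5S,6S,8R)-8-[(1S)-1-bromopropyl]-6-[(tert-butyldimethylsilyl)oxy]-3,5-dichloro-2-(prop-2-en-1-yl)oxocane | C=CC[C@@H]1O[C@@H]([C@@H](Br)CC)C[C@H](O[Si](C)(C)C(C)(C)C)[C@@H](Cl)C[C@@H]1Cl | intermediate
14 | ethynyltriisopropylsilane | C#C[Si](C(C)C)(C(C)C)C(C)C | starting material
15 | vinyl bromide | C=CBr | starting material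
16 | (but-3-en-1-yn-1-yl)triisopropylsilane | C=CC#C[Si](C(C)C)(C(C)C)C(C)C | intermediate
17 | (2S,3S,5S,6S,8R)-8-[(1S)-1-bromopropyl]-6-[(tert-butyldimethylsilyl)oxy]-3,5-dichloro-2-[(2Z)-5-(triisopropylsilyl)pent-2-en-4-yn-1-yl]oxocane | CC(C)[Si](C(C)C)(C(C)C)C#C/C=C\C[C@@H]1O[C@@H]([C@@H](Br)CC)C[C@H](O[Si](C)(C)C(C)(C)C)[C@@H](Cl)C[C@@H]1Cl | intermediate
18 | (2R,4S,5S,7S,8S)-2-[(1S)-1-bromopropyl]-5,7-dichloro-8-[(2Z)-pent-2-en-4-yn-1-yl]oxocan-4-ol | C#C/C=C\C[C@@H]1O[C@@H]([C@@H](Br)CC)C[C@H](O)[C@@H](Cl)C[C@@H]1Cl | intermediate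
19 | (2R,4S,5S,7S,8S)-2-[(1S)-1-bromopropyl]-5,7-dichloro-8-[(2Z)-pent-2-en-4-yn-1-yl]oxocan-4-yl acetate | C#C/C=C\C[C@@H]1O[C@@H]([C@@H](Br)CC)C[C@H](OC(C)=O)[C@@H](Cl)C[C@@H]1Cl | target

**Step count and risks**

Total step count: 15. Longest linear sequence: 14 steps (steps 1–11 and 13–15; step 12 is a one-step side branch).

The three steps most likely to fail, in order of risk:

Step 9. Intermolecular radical addition or 7-exo closure may compete with the 8-endo mode, and the C7 centre may not converge fully on the chloride trans to the C12 side chain. The fallback sets out from 8 and separates ring formation from the C7 question. Acylation of 8 with trichloroacetyl chloride and pyridine gives (3S,4R,6S)-3-bromo-6-[(tert-butyldimethylsilyl)oxy]oct-7-en-4-yl trichloroacetate F1, the most easily activated and best-precedented substrate class. CuCl with 2,2'-bipyridine in hot 1,2-dichloroethane should close it 8-endo to (5S,6S,8R)-8-[(1S)-1-bromopropyl]-6-[(tert-butyldimethylsilyl)oxy]-3,3,5-trichlorooxocan-2-one F2, in which only C9 is a new stereocentre. Zinc dust in acetic acid/THF at 0 °C then removes one of the two activated α-chlorines through the zinc enolate, leaving the unactivated C–Br and C9–Cl bonds alone; protonation, followed if needed by tertiary-amine equilibration of the α-chloro lactone, brings the material back to the route at 10.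

Step 11. The allylsilane may attack the face anti to the C7 chlorine (wrong configuration at C6), or ionisation next to the chlorine may be slow enough for the silyl ether to suffer. The fallback sets out from 10 and reverses the order of bond formation at C6. One equivalent of allylmagnesium bromide at −78 °C adds to the lactone carbonyl to give (3S,5S,6S,8R)-2-allyl-8-[(1S)-1-bromopropyl]-6-[(tert-butyldimethylsilyl)oxy]-3,5-dichlorooxocan-2-ol F3, a hemiketal stabilised by the α-chlorine. Reduction with Et3SiH and Me3SiOTf at −78 °C then passes through the more easily formed C6-allyl oxocarbenium ion; hydride enters on the face that the carbon nucleophile used in step 11, so the opposite C6 configuration results, which is the right one if the chlorine rather than the C12 side chain controls the face. The sequence comes back to the route at 13.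

Step 5. The bromonium ion may form in part at the vinyl group, or the 1,3-induction in ring closure may be weak; the unselective silylation of diol 7 in step 7 is a related downstream hazard. The fallback sets out from 5 and uses the stepwise iodocarbonate–epoxide sequence. IBr in toluene at −80 °C should give (4S,6R)-4-ethenyl-6-[(1S)-1-iodopropyl]-1,3-dioxan-2-one F4 in the most selective variant of the halocarbonate cyclisation. K2CO3 in methanol cleaves the carbonate and closes the trans-epoxide, giving (2S)-1-[(2R,3R)-3-ethyloxiran-2-yl]but-3-en-2-ol F5, whose single hydroxyl is silylated (TBSCl, imidazole) to tert-butyl{[(2S)-1-[(2R,3R)-3-ethyloxiran-2-yl]but-3-en-2-yl]oxy}dimethylsilane F6. MgBr2·OEt2 in ether at −20 °C then opens the epoxide with inversion at C13, the carbon remote from the bulky, inductively deactivating silyloxy branch, and the sequence comes back to the route at 8, bypassing steps 6 and 7.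

**Further compounds**

F1 | step 9 | (3S,4R,6S)-3-bromo-6-[(tert-butyldimethylsilyl)oxy]oct-7-en-4-yl trichloroacetate | C=C[C@@H](O[Si](C)(C)C(C)(C)C)C[C@@H](OC(=O)C(Cl)(Cl)Cl)[C@@H](Br)CC
F2 | step 9 | (5S,6S,8R)-8-[(1S)-1-bromopropyl]-6-[(tert-butyldimethylsilyl)oxy]-3,3,5-trichlorooxocan-2-one | O=C1O[C@@H]([C@@H](Br)CC)C[C@H](O[Si](C)(C)C(C)(C)C)[C@@H](Cl)CC1(Cl)Cl
F3 | step 11 | (3S,5S,6S,8R)-2-allyl-8-[(1S)-1-bromopropyl]-6-[(tert-butyldimethylsilyl)oxy]-3,5-dichlorooxocan-2-ol (C2 epimers) | C=CCC1(O)O[C@@H]([C@@H](Br)CC)C[C@H](O[Si](C)(C)C(C)(C)C)[C@@H](Cl)C[C@@H]1Cl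
F4 | step 5 | (4S,6R)-4-ethenyl-6-[(1S)-1-iodopropyl]-1,3-dioxan-2-one | C=C[C@@H]1C[C@H]([C@@H](I)CC)OC(=O)O1
F5 | step 5 | (2S)-1-[(2R,3R)-3-ethyloxiran-2-yl]but-3-en-2-ol | C=C[C@@H](O)C[C@H]1O[C@@H]1CC
F6 | step 5 | tert-butyl{[(2S)-1-[(2R,3R)-3-ethyloxiran-2-yl]but-3-en-2-yl]oxy}dimethylsilane | C=C[C@@H](O[Si](C)(C)C(C)(C)C)C[C@H]1O[C@@H]1CC
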